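Remark on the chemistry: ring A is the methoxy ring, numbered C1 (carbon bearing the depside carbonyl), C2 (hydroxyl), C4 (methoxy), C6 (2-oxoheptyl arm). Ring B is the pentyl-substituted benzoic acid ring, numbered with primes from the carboxyl-bearing carbon C1′ (C2′ hydroxyl, C4′ depside oxygen, C6′ pentyl).

## Structural features

The target is a depside without stereocentres: two benzene rings joined only through an aryl ester, ring A supplying the acyl part and ring B the phenol oxygen O4′. Ring A carries the ester carbonyl at C1, a free hydroxyl at C2, a methoxy group at C4 and a CH2–C(=O)–pentyl chain at C6; ring B is olivetolic acid, with CO2H at C1′, OH at C2′ and pentyl at C6′. The depside ester is an activated aryl ester flanked by two ortho substituents, so it is hard to make by acylating O4′ and easy to lose to nucleophiles, base or Lewis acid. The C6 ketone is fragile in this setting, because its enol oxygen can reach the C1 carbonyl and close a 3-pentylisocoumarin with expulsion of ring B; the salicylic acid of ring B can also decarboxylate on heating. The real difficulty is therefore threefold: forming the hindered C1–carbonyl/O4′ linkage, telling the C2 oxygen from the C4 oxygen (and O4′ from O2′), and unveiling ketone, two phenols and the acid under neutral conditions. The key step exploits the fact that on ring A the ester carbonyl carbon on C1 and the side-chain methylene on C6 are ortho neighbours next to the C2 oxygen, which is the pattern left when a 3-alkoxyaryne inserts into an activated C–C bond.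

## Logic of the disconnections

26 to 25: the three O–CH2Ph bonds (at O2, at O2′ and at the C1′ carboxyl) are cut last. One neutral hydrogenolysis then frees every polar group at once, and no acid, base or Lewis acid meets the finished ketone–depside array. The demand is that every temporary group in 25 is benzylic and that ketone and aryl ester are inert to hydrogen on palladium.

25 to 21 and 23 (through 24): the bond between the ketone carbonyl and the pentyl chain is cut. The ketone is thereby introduced only after the depside exists, so no enolisable ketone is present when the ester is formed. The side chain shrinks to an acetic acid arm. The forward step needs a carbon nucleophile that ignores three esters, one of them activated; an organozinc under palladium catalysis meets this.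

21 to 20: the O–C(CH3)3 bond is cut. The tert-butyl ester is the hindered, poorly electrophilic spectator carbonyl that the key step requires, and acid removes it without touching benzyl groups. The demand is that the tert-butyl cation is intercepted before it alkylates the electron-rich rings.

20 to 9 and 18 (through 19): the C6–CH2 and C1–C(=O) bonds of ring A are cut together. Both arise when 19 inserts into the CH2–C(=O)OAr bond of 18, so the hindered ester is never made by O-acylation. The target falls into two arenes of similar size. The forward step must add the nucleophile at the aryne carbon remote from the benzyloxy group, make the aryl anion choose the aryl ester carbonyl over the tert-butyl one, and meet no free hydroxyl.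

18 to 16 and 17: the acyl C–O bond at O4′ is cut. Here O4′ is acylated by an unhindered malonyl group, which is easy. The demand is mild activation, because 18 is an activated ester with an acidic methylene.

16 back to 10 (through 15, 14, 13, 12): the O4′–Si bond, two O–benzyl bonds, the oxidation level of the C1′ carbon and finally the C1′–CHO bond are cut. Formylation of 10 goes para to a hydroxyl and so places the carbon between hydroxyl and pentyl; a direct carboxylation could also place it between the two hydroxyls. In 12 one hydroxyl is chelated to the carbonyl, so O4′ alone can be silylated. The demands are an aldehyde oxidation without ring chlorination and benzylation of the chelated O2′ without loss of the silyl ether.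

9 back to 1 (through 8, 7, 6, 2): the O–S bond of the triflate, the O–benzyl bond, the C–Si bond and two carbamate O–C bonds are cut. Silicon must sit on the carbon between the two resorcinol oxygens of 1, para to the methoxy group. A mono-benzylated mono-carbamate of 1 would offer two positions ortho to the carbamate, one flanked by benzyloxy and one by methoxy, with nearly equal acidity, and benzylic lithiation would threaten as well. Silylation is therefore done on symmetric 2, where only the wanted carbon lies between two strong directing groups, and the oxygens are told apart afterwards by mono-benzylation of symmetric 7. The price is one statistical step and the need to keep 7 and 8 away from acid.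

23 to 22: the C–Zn bond is cut; zinc insertion into the primary bromide makes the ester-tolerant nucleophile.

## Other disconnections considered

Alternative 1: Ring A is taken apart at C1–C2 and C5–C6, back to the aryl ynoate A2 and the electron-rich diene A3. Heating the two should give a cycloadduct that loses methanol and the silyl group to leave A1, with the C2 hydroxyl and C4 methoxy group already differentiated by the diene.
- In its favour: the depside C–O bond is made on an unhindered ynoic acid. The oxygen pattern of ring A is set by the reagent, not by protecting-group work; on this point the alternative is better than the chosen plan, which pays one statistical benzylation for the same differentiation. Ring A needs no separate arene precursor.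
- Against it here: A2 is a strongly activated Michael acceptor and acyl donor that carries a free phenol on ring B. The propargylic methylene between alkyne and ketal invites isomerisation to an allenoate. Stepwise Mukaiyama–Michael addition of A3 without ring closure can compete with the cycloaddition. The ketone must travel as a dioxolane, and its removal needs aqueous acid on a molecule that then holds the free C2 hydroxyl, the activated ester and the ketone together.
- Comparison: on structure the two plans are equal in avoiding acylation of O4′ by a hindered acid. On mechanism neither is clearly safer: a reagent-free thermal cycloaddition against an insertion that depends on a carbonyl choice. On step economy the alternative is probably equal or slightly better up to the key step, but it ends with an acidic deprotection where the chosen plan ends with a neutral hydrogenolysis.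

Alternative 2: The cut runs through the C(=O)–O4′ bond and the C1–C6 bond of ring A, giving benzyl olivetolate A6 and the diketo-dioxinone A5. On heating, A5 should lose acetone and expose a ketene function that O4′ of A6 captures; the open chain then closes ring A by aldol condensation between C1 and C6 and dehydrates to A4.
- In its favour: the route is biomimetic and the ester forms by neutral ketene capture, so it is equal to the chosen plan in avoiding hindered acylation. Depside bond and ring A arise in one operation. A6 needs no protection at O2′, which makes the alternative better in protecting-group economy.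
- Against it here: phenols are weaker ketene traps than alcohols, and O4′ is further deactivated by the para ester. The captured chain is an aryl polyketo ester, so under the base or acid needed for aromatisation O-cyclisation with loss of the aryloxide can compete with C-cyclisation. A4 has a free C4 hydroxyl that must be methylated selectively beside two chelated phenols, an extra step on a base-sensitive depside. A5 needs a multi-step assembly, and the dioxolane again forces an acidic last step.
- Comparison: structurally equal on the ester. Mechanistically the ring closure must win against loss of aryloxide, a problem of the same kind as the carbonyl choice in the chosen plan. Step economy is roughly equal once methylation, deketalisation and the synthesis of A5 are counted.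

Alternative 3: The carbonyl carbon itself is removed: C1–C(=O) and C(=O)–O4′ are cut to give aryl iodide A8, carbon monoxide and A6. Zerovalent palladium, formed from Pd(OAc)2 and a wide-bite-angle bisphosphine, should insert into the C1–I bond; carbon monoxide inserts, and O4′ of A6 captures the aroylpalladium to give A7.
- In its favour: this is the most modular plan with the simplest coupling partners, and it is better than the chosen plan in the length of the route to them. No aryne precursor is needed.
- Against it here: the C1–I bond is flanked by two ortho substituents on an electron-rich ring, so oxidative addition and carbon monoxide insertion are slow and reduction can compete. Aryloxycarbonylation with an electron-poor phenol is the least favourable version of the reaction. A7 carries a C2 methyl ether that must be cleaved selectively with a Lewis acid such as BCl3 next to the ester and ketal that must survive, and the ketone is again unmasked by acid.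
- Comparison: structurally equal in that the hindered ester is not made by classical acylation. Mechanistically both the acylpalladium capture and the aryne insertion have precedent for simpler partners only. The alternative is better before its key step and worse after it, because of the selective O-demethylation.

Key step: step 12

## Route

Step 1
Reactants: 1 5-methoxyresorcinol
Product: 2 5-methoxy-1,3-phenylene bis(N-isopropylcarbamate)
Conditions: i-PrNCO (2.3 equiv), Et3N (cat.), CH2Cl2, rt
Reagents that add atoms: isopropyl isocyanate, CC(C)N=C=O
Why: Base-catalysed addition of both phenols to the isocyanate (carbamoylation); carbamoylating both hydroxyls keeps the molecule symmetric, so the only ring carbon flanked by two carbamates is the one that must carry silicon.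

Step 2
Reactants: 2 5-methoxy-1,3-phenylene bis(N-isopropylcarbamate)
Product: 6 5-methoxy-2-(trimethylsilyl)-1,3-phenylene bis(N-isopropylcarbamate), via bis(N-silyl) carbamate 3 (not isolated), via C2-lithio bis(N-silyl) carbamate 4 (not isolated), via C2-silyl bis(N-silyl) carbamate 5 (not isolated)
Conditions: TMSOTf, TMEDA, Et2O, 0 °C to rt; n-BuLi, TMEDA, −78 °C; TMSCl, −78 °C to rt; aq. NH4Cl
Reagents that add atoms: chlorotrimethylsilane, C[Si](C)(C)Cl
Why: Directed ortho-metalation of an O-aryl N-isopropylcarbamate protected in situ on nitrogen; the carbon between the two carbamates should be the most acidic and best chelated site because a carbamate outranks methoxy as a directing group, the quench at −78 °C forestalls an anionic Fries shift, and aqueous work-up removes the N-silyl groups.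

Step 3
Reactants: 6 5-methoxy-2-(trimethylsilyl)-1,3-phenylene bis(N-isopropylcarbamate)
Product: 7 5-methoxy-2-(trimethylsilyl)benzene-1,3-diol
Conditions: Et2NH, DBU, MeCN, 40 °C; pH 7 buffer work-up
Reagents that add atoms: none
Why: E1cB cleavage of N-monoalkyl aryl carbamates: DBU removes N–H, isopropyl isocyanate is expelled and trapped by diethylamine as a urea; the medium is never acidic, which the protodesilylation-prone electron-rich arylsilane requires.

Step 4
Reactants: 7 5-methoxy-2-(trimethylsilyl)benzene-1,3-diol
Product: 8 3-(benzyloxy)-5-methoxy-2-(trimethylsilyl)phenol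
Conditions: BnBr (0.95 equiv), K2CO3 (1.0 equiv), acetone, rt; recovered 7 recycled
Reagents that add atoms: benzyl bromide, BrCc1ccccc1
Why: Williamson mono-etherification of a symmetric diol; either hydroxyl gives the same product, so the only issue is mono- against bis-alkylation, which is handled by limiting the halide and recycling the diol.

Step 5
Reactants: 8 3-(benzyloxy)-5-methoxy-2-(trimethylsilyl)phenol
Product: 9 3-(benzyloxy)-5-methoxy-2-(trimethylsilyl)phenyl trifluoromethanesulfonate
Conditions: Tf2O, pyridine, CH2Cl2, 0 °C
Reagents that add atoms: trifluoromethanesulfonic anhydride, O=S(=O)(OS(=O)(=O)C(F)(F)F)C(F)(F)F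
Why: O-Sulfonylation of an ortho-silyl phenol, the standard last step towards an ortho-silylaryl triflate; the electron-withdrawing triflate should also steady the C–Si bond against ipso-protonation.

Step 6
Reactants: 10 olivetol
Product: 12 2,4-dihydroxy-6-pentylbenzaldehyde, via aryl iminium chloride 11 (not isolated)
Conditions: POCl3, DMF, 0 °C to rt; H2O, 50 °C
Reagents that add atoms: N,N-dimethylformamide, CN(C)C=O; water, O
Why: Vilsmeier–Haack formylation; the chloroiminium ion attacks a 5-alkylresorcinol para to one hydroxyl and ortho to the other, i.e. next to the pentyl group (both such carbons are equivalent), which fixes the olivetolic acid substitution pattern.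

Step 7
Reactants: 12 2,4-dihydroxy-6-pentylbenzaldehyde
Product: 13 2-hydroxy-6-pentyl-4-[(triisopropylsilyl)oxy]benzaldehyde
Conditions: TIPSCl (1.05 equiv), imidazole, CH2Cl2, 0 °C
Reagents that add atoms: chlorotriisopropylsilane, CC(C)[Si](Cl)(C(C)C)C(C)C
Why: Selective O-silylation; the C2′ hydroxyl is held in a hydrogen bond to the aldehyde, so the bulky silyl chloride should take the free, more acidic para hydroxyl O4′.

Step 8
Reactants: 13 2-hydroxy-6-pentyl-4-[(triisopropylsilyl)oxy]benzaldehyde
Product: 14 2-hydroxy-6-pentyl-4-[(triisopropylsilyl)oxy]benzoic acid
Conditions: NaClO2, NaH2PO4, 2-methyl-2-butene, t-BuOH/THF/H2O, 0 °C to rt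
Reagents that add atoms: sodium chlorite, [Na+].[O-]Cl=O
Why: Pinnick (Lindgren) oxidation, a chlorite oxidation that tolerates hydroxybenzaldehydes; the alkene scavenges hypochlorous acid and so shields the electron-rich ring from chlorination, and the buffered medium should leave the aryl silyl ether intact.

Step 9
Reactants: 14 2-hydroxy-6-pentyl-4-[(triisopropylsilyl)oxy]benzoic acid
Product: 15 benzyl 2-(benzyloxy)-6-pentyl-4-[(triisopropylsilyl)oxy]benzoate
Conditions: BnBr (2.5 equiv), K2CO3, DMF, rt to 50 °C
Reagents that add atoms: benzyl bromide, BrCc1ccccc1
Why: Double O-alkylation: the carboxylate is benzylated first (SN2 at the halide, indifferent to the hindrance around the carboxyl), then the chelated phenoxide; anhydrous carbonate should leave the triisopropylsilyl ether in place.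

Step 10
Reactants: 15 benzyl 2-(benzyloxy)-6-pentyl-4-[(triisopropylsilyl)oxy]benzoate
Product: 16 benzyl 2-(benzyloxy)-4-hydroxy-6-pentylbenzoate
Conditions: TBAF, AcOH, THF, 0 °C
Reagents that add atoms: none
Why: Fluoride cleavage of the aryl silyl ether; acetic acid buffers the phenoxide so that the benzyl ester is not attacked.

Step 11
Reactants: 16 benzyl 2-(benzyloxy)-4-hydroxy-6-pentylbenzoate; 17 mono-tert-butyl malonate
Product: 18 tert-butyl 3-(benzyloxy)-4-[(benzyloxy)carbonyl]-5-pentylphenyl malonate
Conditions: DCC, DMAP (cat.), CH2Cl2, 0 °C
Reagents that add atoms: none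
Why: Steglich-type esterification (malonic half esters are activated by carbodiimides very readily); O4′ is the only free nucleophile, and low temperature with only catalytic base limits E1cB loss of aryloxide from the activated ester product.

Step 12
Reactants: 9 3-(benzyloxy)-5-methoxy-2-(trimethylsilyl)phenyl trifluoromethanesulfonate; 18 tert-butyl 3-(benzyloxy)-4-[(benzyloxy)carbonyl]-5-pentylphenyl malonate
Product: 20 benzyl 2-(benzyloxy)-4-{[2-(benzyloxy)-6-(2-tert-butoxy-2-oxoethyl)-4-methoxybenzoyl]oxy}-6-pentylbenzoate, via 3-benzyloxy-5-methoxybenzyne 19 (not isolated)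
Conditions: CsF (3 equiv), MeCN, 60 °C, 9 (1.3 equiv) added slowly
Reagents that add atoms: none
Why: Fluoride removes the silyl group of 9 and triflate leaves, giving aryne 19, while the same basic medium forms the enolate of malonate 18. The enolate carbon should add to the aryne carbon remote from the benzyloxy group (future C6), because the electronegative oxygen on the neighbouring carbon distorts the aryne and stabilises the anion that develops next to it (future C1). This aryl anion attacks the aryl ester carbonyl (4-exo-trig), and the strained benzocyclobutenoxide opens by C–C cleavage to the tert-butyl ester enolate, which is protonated by further 18; the C6–CH2 and C1–C(=O) bonds thus form as the malonate C–C bond breaks, no ring stays closed and no stereocentre is created. The closest known reaction type is the acyl-alkylation of arynes, i.e. σ-insertion into the C–C bond of malonates and β-keto esters. Three selectivities are needed: the site of addition to the aryne, the choice of carbonyl, and fragmentation of the four-membered ring in preference to loss of aryloxide. The first is secured by the C2 benzyloxy group, the second by the higher electrophilicity of an aryl ester and the bulk of the tert-butyl ester. For the third, ring strain drives the C–C cleavage, and even if aryloxide were expelled, the strained benzocyclobutenone (or an aroyl fluoride derived from it) should be re-opened or re-acylated by the same aryloxide in the dry aprotic medium, converging on 20. Every hydroxyl is protected, so O-arylation cannot compete, and 20 is far less acidic than 18, which disfavours a second arylation.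

Step 13
Reactants: 20 benzyl 2-(benzyloxy)-4-{[2-(benzyloxy)-6-(2-tert-butoxy-2-oxoethyl)-4-methoxybenzoyl]oxy}-6-pentylbenzoate
Product: 21 {3-(benzyloxy)-2-[(3-(benzyloxy)-4-[(benzyloxy)carbonyl]-5-pentylphenoxy)carbonyl]-5-methoxyphenyl}acetic acid
Conditions: TFA, Et3SiH, CH2Cl2, 0 °C to rt
Reagents that add atoms: none
Why: Acidolysis of the tert-butyl ester by alkyl–oxygen cleavage; benzyl ethers, the benzyl ester and the aryl ester should survive trifluoroacetic acid at room temperature, and the silane reduces the tert-butyl cation before it can alkylate the electron-rich rings.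

Step 14
Reactants: 22 1-bromopentane
Product: 23 pentylzinc bromide
Conditions: Zn dust (activated with 1,2-dibromoethane and TMSCl), LiCl, THF, 50 °C
Reagents that add atoms: zinc, [Zn]
Why: LiCl-mediated oxidative insertion of zinc into a primary alkyl bromide; the organozinc halide transmetalates readily but is inert to esters and ketones.

Step 15
Reactants: 21 {3-(benzyloxy)-2-[(3-(benzyloxy)-4-[(benzyloxy)carbonyl]-5-pentylphenoxy)carbonyl]-5-methoxyphenyl}acetic acid; 23 pentylzinc bromide
Product: 25 benzyl 2-(benzyloxy)-4-{[2-(benzyloxy)-4-methoxy-6-(2-oxoheptyl)benzoyl]oxy}-6-pentylbenzoate, via arylacetyl chloride 24 (not isolated)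
Conditions: (COCl)2, DMF (cat.), CH2Cl2, 0 °C to rt, evaporate; 23, Pd(PPh3)4 (5 mol %), THF, 0 °C to rt; aq. NH4Cl
Reagents that add atoms: none
Why: Acid chloride formation without amine base (which would invite ketene formation or attack of the carboxylate on the neighbouring aryl ester), then Negishi acylation: zerovalent palladium inserts into the C–Cl bond, the pentyl group is transferred from zinc and reductive elimination gives the ketone; the organozinc should leave the depside and the benzyl ester untouched.

Step 16
Reactants: 25 benzyl 2-(benzyloxy)-4-{[2-(benzyloxy)-4-methoxy-6-(2-oxoheptyl)benzoyl]oxy}-6-pentylbenzoate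
Product: 26 2-hydroxy-4-{[2-hydroxy-4-methoxy-6-(2-oxoheptyl)benzoyl]oxy}-6-pentylbenzoic acid (CNP0358566.0)
Conditions: H2 (1 atm), Pd/C, EtOAc, rt
Reagents that add atoms: none
Why: Hydrogenolysis of two benzyl ethers and one benzyl ester under neutral conditions; the aliphatic ketone, the aryl ester and the arenes should not be reduced, and the absence of acid or base avoids isocoumarin formation and decarboxylation.

## Compound list

1 | 5-methoxyresorcinol | COc1cc(O)cc(O)c1 | starting material
2 | 5-methoxy-1,3-phenylene bis(N-isopropylcarbamate) | COc1cc(OC(=O)NC(C)C)cc(OC(=O)NC(C)C)c1 | intermediate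
3 | 5-methoxy-1,3-phenylene bis[N-isopropyl-N-(trimethylsilyl)carbamate] | COc1cc(OC(=O)N(C(C)C)[Si](C)(C)C)cc(OC(=O)N(C(C)C)[Si](C)(C)C)c1 | intermediate
4 | [2,6-bis({[isopropyl(trimethylsilyl)amino]carbonyl}oxy)-4-methoxyphenyl]lithium | COc1cc(OC(=O)N(C(C)C)[Si](C)(C)C)c([Li])c(OC(=O)N(C(C)C)[Si](C)(C)C)c1 | intermediate
5 | 5-methoxy-2-(trimethylsilyl)-1,3-phenylene bis[N-isopropyl-N-(trimethylsilyl)carbamate] | COc1cc(OC(=O)N(C(C)C)[Si](C)(C)C)c([Si](C)(C)C)c(OC(=O)N(C(C)C)[Si](C)(C)C)c1 | intermediate
6 | 5-methoxy-2-(trimethylsilyl)-1,3-phenylene bis(N-isopropylcarbamate) | COc1cc(OC(=O)NC(C)C)c([Si](C)(C)C)c(OC(=O)NC(C)C)c1 | intermediate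
7 | 5-methoxy-2-(trimethylsilyl)benzene-1,3-diol | COc1cc(O)c([Si](C)(C)C)c(O)c1 | intermediate
8 | 3-(benzyloxy)-5-methoxy-2-(trimethylsilyl)phenol | COc1cc(O)c([Si](C)(C)C)c(OCc2ccccc2)c1 | intermediate
9 | 3-(benzyloxy)-5-methoxy-2-(trimethylsilyl)phenyl trifluoromethanesulfonate | COc1cc(OCc2ccccc2)c([Si](C)(C)C)c(OS(=O)(=O)C(F)(F)F)c1 | intermediate
10 | olivetol (5-pentylbenzene-1,3-diol) | CCCCCc1cc(O)cc(O)c1 | starting material
11 | N-[(2,4-dihydroxy-6-pentylphenyl)methylidene]-N-methylmethanaminium chloride | CCCCCc1cc(O)cc(O)c1C=[N+](C)C.[Cl-] | intermediate
12 | 2,4-dihydroxy-6-pentylbenzaldehyde | CCCCCc1cc(O)cc(O)c1C=O | intermediate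
13 | 2-hydroxy-6-pentyl-4-[(triisopropylsilyl)oxy]benzaldehyde | CCCCCc1cc(O[Si](C(C)C)(C(C)C)C(C)C)cc(O)c1C=O | intermediate
14 | 2-hydroxy-6-pentyl-4-[(triisopropylsilyl)oxy]benzoic acid | CCCCCc1cc(O[Si](C(C)C)(C(C)C)C(C)C)cc(O)c1C(=O)O | intermediate
15 | benzyl 2-(benzyloxy)-6-pentyl-4-[(triisopropylsilyl)oxy]benzoate | CCCCCc1cc(O[Si](C(C)C)(C(C)C)C(C)C)cc(OCc2ccccc2)c1C(=O)OCc3ccccc3 | intermediate
16 | benzyl 2-(benzyloxy)-4-hydroxy-6-pentylbenzoate | CCCCCc1cc(O)cc(OCc2ccccc2)c1C(=O)OCc3ccccc3 | intermediate
17 | mono-tert-butyl malonate (3-tert-butoxy-3-oxopropanoic acid) | CC(C)(C)OC(=O)CC(=O)O | starting material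
18 | tert-butyl 3-(benzyloxy)-4-[(benzyloxy)carbonyl]-5-pentylphenyl malonate | CC(C)(C)OC(=O)CC(=O)Oc1cc(OCc2ccccc2)c(C(=O)OCc2ccccc2)c(CCCCC)c1 | intermediate
19 | 3-(benzyloxy)-5-methoxybenzyne | COC1=CC#CC(OCc2ccccc2)=C1 | intermediate
20 | benzyl 2-(benzyloxy)-4-{[2-(benzyloxy)-6-(2-tert-butoxy-2-oxoethyl)-4-methoxybenzoyl]oxy}-6-pentylbenzoate | CC(C)(C)OC(=O)Cc1cc(OC)cc(OCc2ccccc2)c1C(=O)Oc1cc(OCc2ccccc2)c(C(=O)OCc2ccccc2)c(CCCCC)c1 | intermediate
21 | {3-(benzyloxy)-2-[(3-(benzyloxy)-4-[(benzyloxy)carbonyl]-5-pentylphenoxy)carbonyl]-5-methoxyphenyl}acetic acid | OC(=O)Cc1cc(OC)cc(OCc2ccccc2)c1C(=O)Oc1cc(OCc2ccccc2)c(C(=O)OCc2ccccc2)c(CCCCC)c1 | intermediate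
22 | 1-bromopentane | CCCCCBr | starting material
23 | pentylzinc bromide | CCCCC[Zn]Br | intermediate
24 | {3-(benzyloxy)-2-[(3-(benzyloxy)-4-[(benzyloxy)carbonyl]-5-pentylphenoxy)carbonyl]-5-methoxyphenyl}acetyl chloride | ClC(=O)Cc1cc(OC)cc(OCc2ccccc2)c1C(=O)Oc1cc(OCc2ccccc2)c(C(=O)OCc2ccccc2)c(CCCCC)c1 | intermediate
25 | benzyl 2-(benzyloxy)-4-{[2-(benzyloxy)-4-methoxy-6-(2-oxoheptyl)benzoyl]oxy}-6-pentylbenzoate | CCCCCC(=O)Cc1cc(OC)cc(OCc2ccccc2)c1C(=O)Oc1cc(OCc2ccccc2)c(C(=O)OCc2ccccc2)c(CCCCC)c1 | intermediate
26 | 2-hydroxy-4-{[2-hydroxy-4-methoxy-6-(2-oxoheptyl)benzoyl]oxy}-6-pentylbenzoic acid (CNP0358566.0) | CCCCCC(=O)Cc1cc(OC)cc(O)c1C(=O)Oc1cc(O)c(C(=O)O)c(CCCCC)c1 | target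

## Step count and least certain steps

Total step count: 16. Longest linear sequence: 10 steps from olivetol 10 (steps 6, 7, 8, 9, 10, 11, 12, 13, 15, 16). The aryne branch (steps 1 to 5) and the organozinc (step 14) are convergent.

Step 12 (key step). Most likely to go wrong: migration of the tert-butyl ester carbonyl in place of the aryl ester carbonyl; loss of aryloxide from the four-membered intermediate without recapture; E1cB fragmentation of 18 to a ketene and ring B phenoxide, followed by O-arylation of that phenoxide by the aryne; and a second arylation of the product. The cause is that 18 is an activated ester with an acidic methylene, and the choice between two ester carbonyls has only been argued by analogy. Fallback: separate the insertion from depside formation, setting out from 17, 9 and 16 and returning at 20. Acid 17 is esterified with allyl alcohol (DCC) to allyl tert-butyl malonate F1. Aryne 19 (from 9, CsF, MeCN) is inserted into F1, where the unhindered allyl ester carbonyl should migrate, to give allyl 2-(benzyloxy)-6-(2-tert-butoxy-2-oxoethyl)-4-methoxybenzoate F2. Tsuji–Trost deallylation (Pd(PPh3)4, morpholine) gives 2-(benzyloxy)-6-(2-tert-butoxy-2-oxoethyl)-4-methoxybenzoic acid F3. Esterification of F3 with 16 through the mixed trifluoroacetic anhydride (TFAA, toluene, rt) returns to 20. This fallback does acylate a phenol with the hindered acid, but before any ketone is present.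

Step 2. Most likely to go wrong: metalation at the carbon between a carbamate and the methoxy group in place of the carbon between the two carbamates, or an anionic Fries shift of a carbamoyl group before the silyl quench. The cause is that all three free ring positions are flanked by two oxygens. Fallback: fix the position with a halogen, setting out from 1 and returning at 7. Iodination under aqueous bicarbonate (I2, NaHCO3, H2O, 0 °C), the conditions that direct iodine between the hydroxyls of resorcinols, should give 2-iodo-5-methoxybenzene-1,3-diol F4; the symmetric isomer is recognisable by its two equivalent ring hydrogens. Bis-O-silylation with hexamethyldisilazane gives 2-iodo-5-methoxy-1,3-bis(trimethylsilyloxy)benzene F5. Iodine–lithium exchange (n-BuLi, THF, −78 °C) with retro-Brook 1,3 O-to-C silyl shift gives lithium 5-methoxy-2-(trimethylsilyl)-3-(trimethylsilyloxy)phenolate F6, and hydrolysis of the remaining O–Si bond on buffered work-up returns to 7.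

Step 4. Most likely to go wrong: over-alkylation to the bis-ether, and loss of the silyl group by ipso-protonation of the very electron-rich ring of 7 or 8 during work-up and chromatography. Fallback: desymmetrise at the carbamate stage so that the diol is never freed, setting out from 6 and returning at 9. Partial E1cB cleavage (Et2NH, limiting DBU, MeCN, rt, stopped at partial conversion) gives 3-hydroxy-5-methoxy-2-(trimethylsilyl)phenyl N-isopropylcarbamate F7. Benzylation (BnBr, K2CO3, acetone) gives 3-(benzyloxy)-5-methoxy-2-(trimethylsilyl)phenyl N-isopropylcarbamate F8. One-pot carbamate cleavage and triflation (Et2NH, DBU, MeCN, 40 °C; then PhNTf2) returns to 9.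

Step 15. Most likely to go wrong: decarbonylation of the arylacetyl–palladium intermediate or β-hydride elimination from the pentyl–palladium species; closure of the acid or acid chloride onto the neighbouring aryl ester with expulsion of ring B; and zinc-halide-promoted enol lactonisation of the product ketone onto the depside carbonyl. Fallback: use a milder, isolable acyl donor, setting out from 21 and returning at 25. Thioesterification (EtSH, DCC, DMAP cat., CH2Cl2, 0 °C) gives S-ethyl {3-(benzyloxy)-2-[(3-(benzyloxy)-4-[(benzyloxy)carbonyl]-5-pentylphenoxy)carbonyl]-5-methoxyphenyl}ethanethioate F9, and Fukuyama coupling of F9 with 23 (PdCl2(PPh3)2, THF/toluene, rt) returns to 25.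

## Further compounds

F1 | step 12 | allyl tert-butyl malonate | C=CCOC(=O)CC(=O)OC(C)(C)C
F2 | step 12 | allyl 2-(benzyloxy)-6-(2-tert-butoxy-2-oxoethyl)-4-methoxybenzoate | C=CCOC(=O)c1c(OCc2ccccc2)cc(OC)cc1CC(=O)OC(C)(C)C
F3 | step 12 | 2-(benzyloxy)-6-(2-tert-butoxy-2-oxoethyl)-4-methoxybenzoic acid | OC(=O)c1c(OCc2ccccc2)cc(OC)cc1CC(=O)OC(C)(C)C
F4 | step 2 | 2-iodo-5-methoxybenzene-1,3-diol | COc1cc(O)c(I)c(O)c1
F5 | step 2 | 2-iodo-5-methoxy-1,3-bis(trimethylsilyloxy)benzene | COc1cc(O[Si](C)(C)C)c(I)c(O[Si](C)(C)C)c1
F6 | step 2 | lithium 5-methoxy-2-(trimethylsilyl)-3-(trimethylsilyloxy)phenolate | COc1cc(O[Si](C)(C)C)c([Si](C)(C)C)c([O-])c1.[Li+]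
F7 | step 4 | 3-hydroxy-5-methoxy-2-(trimethylsilyl)phenyl N-isopropylcarbamate | COc1cc(O)c([Si](C)(C)C)c(OC(=O)NC(C)C)c1
F8 | step 4 | 3-(benzyloxy)-5-methoxy-2-(trimethylsilyl)phenyl N-isopropylcarbamate | COc1cc(OCc2ccccc2)c([Si](C)(C)C)c(OC(=O)NC(C)C)c1
F9 | step 15 | S-ethyl {3-(benzyloxy)-2-[(3-(benzyloxy)-4-[(benzyloxy)carbonyl]-5-pentylphenoxy)carbonyl]-5-methoxyphenyl}ethanethioate | CCSC(=O)Cc1cc(OC)cc(OCc2ccccc2)c1C(=O)Oc1cc(OCc2ccccc2)c(C(=O)OCc2ccccc2)c(CCCCC)c1
A1 | alternative 1 | benzyl 2-hydroxy-4-({2-hydroxy-4-methoxy-6-[(2-pentyl-1,3-dioxolan-2-yl)methyl]benzoyl}oxy)-6-pentylbenzoate | CCCCCC1(OCCO1)Cc1cc(OC)cc(O)c1C(=O)Oc1cc(O)c(C(=O)OCc2ccccc2)c(CCCCC)c1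
A2 | alternative 1 | benzyl 2-hydroxy-6-pentyl-4-{[4-(2-pentyl-1,3-dioxolan-2-yl)but-2-ynoyl]oxy}benzoate | CCCCCC1(OCCO1)CC#CC(=O)Oc1cc(O)c(C(=O)OCc2ccccc2)c(CCCCC)c1
A3 | alternative 1 | 1,3-dimethoxy-1-(trimethylsilyloxy)buta-1,3-diene | COC(=C)C=C(OC)O[Si](C)(C)C
A4 | alternative 2 | benzyl 4-({2,4-dihydroxy-6-[(2-pentyl-1,3-dioxolan-2-yl)methyl]benzoyl}oxy)-2-hydroxy-6-pentylbenzoate | CCCCCC1(OCCO1)Cc1cc(O)cc(O)c1C(=O)Oc1cc(O)c(C(=O)OCc2ccccc2)c(CCCCC)c1
A5 | alternative 2 | 2,2-dimethyl-6-[2,4-dioxo-5-(2-pentyl-1,3-dioxolan-2-yl)pentyl]-4H-1,3-dioxin-4-one | CCCCCC1(CC(=O)CC(=O)CC2=CC(=O)OC(C)(C)O2)OCCO1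
A6 | alternative 2 | benzyl 2,4-dihydroxy-6-pentylbenzoate (benzyl olivetolate) | CCCCCc1cc(O)cc(O)c1C(=O)OCc1ccccc1
A7 | alternative 3 | benzyl 4-({2,4-dimethoxy-6-[(2-pentyl-1,3-dioxolan-2-yl)methyl]benzoyl}oxy)-2-hydroxy-6-pentylbenzoate | CCCCCC1(OCCO1)Cc1cc(OC)cc(OC)c1C(=O)Oc1cc(O)c(C(=O)OCc2ccccc2)c(CCCCC)c1
A8 | alternative 3 | 2-[(2-iodo-3,5-dimethoxyphenyl)methyl]-2-pentyl-1,3-dioxolane | CCCCCC1(OCCO1)Cc1cc(OC)cc(OC)c1I
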